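The runs come from a simulation for an exercise.

**The flask.** Read the earlier runs first. E meets J, D is the product, and L is a further species in the flask. The new flasks differ in J.

| flask | E | J | L | remark | time |
|---|---|---|---|---|---|
| spring | 5 mM | 13 mM | 1 mM | run made earlier |  |
| noon | 5 mM | 37 mM | 1 mM | run made earlier |  |
| gamma | 5.0 mM | 60.0 mM | 1.00 mM |  | 2.5 min |
| eta | 5.0 mM | 30.0 mM | 1.00 mM |  | 2.5 min |
| alpha | 5.0 mM | 15.0 mM | 1.00 mM |  | 2.5 min |

| run | time / min | E / % | D / % |
|---|---|---|---|
| spring | 0.333 | 61.5 | 21.0 |
| spring | 0.667 | 51.3 | 30.1 |
| spring | 1.00 | 45.4 | 34.0 |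
| spring | 1.33 | 42.3 | 37.7 |
| spring | 2.00 | 39.1 | 40.8 |
| spring | 2.50 | 38.8 | 41.2 |
| noon | 0.333 | 43.6 | 38.8 |
| noon | 0.667 | 32.7 | 48.2 |
| noon | 1.00 | 28.0 | 51.8 |
| noon | 1.33 | 25.3 | 54.6 |
| noon | 2.00 | 24.9 | 56.3 |
| noon | 2.50 | 25.0 | 55.6 |

(readings scatter by 0.5 percentage points)

- the numbers in the tables scatter by 0.5 percentage points (one standard deviation)

* part of the E that has reacted at the end, gamma
* part of the E that has reacted at the end, eta
* part of the E that has reacted at the end, alpha
* what raising the concentration of J from its lowest to its highest value here does to the part of the E that has reacted (changes below 5 percentage points count as none) (no change / it falls / it rises)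

**The gap.** I took E and D from the E charged at the last reading of each run. That left 20.0% in spring and 19.4% in noon. Then I divided the charge of L by the charge of E and called this the L toll, the share of E that L claims if one L takes one E: 20.0%. The gap read close to the toll, so I treated the toll as a fixed correction and reckoned E and D in the remainder.

**Bench rule.** The usual rule says the final ratio of D to E follows J. It read 1.06 in spring and 2.22 in noon. J rose by a factor of 2.85, but the ratio rose by 2.09, so the plain rule failed. So I scaled the spring ratio by the charge of J raised to a power read from the two runs, 0.707.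

**My reckoning.** This gave 63.2% reacted for alpha, 72.6% for eta and 80.6% for gamma. Alpha and eta lay between the runs in their charge of J. Gamma lay past the border, with J 1.62 times the noon charge, so I trusted it least.

**The forecast.** It gave 80% for gamma, 72% for eta and 63% for alpha, and said of the reacted part, as J goes up: it rises. Among its grounds stood “L probably takes up E quickly”. It differed from my reckoning by a point at most.

**The result.** The flask gave 80.8% for gamma, 73.1% for eta and 63.2% for alpha. Of the reacted part, as J goes up: it rises, by 18 percentage points.

    E + J ⇌ X + D (K = 0.0840, k = 1.60 M⁻¹ s⁻¹)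
    J + X ⇌ Z, settled at all times (K = 18000 M⁻¹)
    E + L → G (k = 30.0 M⁻¹ s⁻¹)
    2 J → Q (k = 1.50 M⁻¹ s⁻¹)

**The toll again.** In gamma, G stood at 19.9% of the E charged at 2.50 min, matching the toll. L, the limiting reagent of that loss, was down to 0.302% of its charge. A neighbour of eta charged with 20 mM of E has a toll of 5.00%. There G stood at 5.00%, D at 37.0%, and 42.0% of its E had reacted.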